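**Retrosynthetic overview**

- C7–Br is cut last (bromination ortho to the 6-OH of 9). 9 comes from 7 by one hydrogenation (C2'=C3' alkene and O-benzyl ether).
- Key cut in 7: the ring bond O1–C2 and the side-chain bond C1'–C2' are formed together by an enantioselective Pd(II) oxypalladation/Heck domino reaction. The precursors are the achiral open-chain 2'-hydroxyaryl β,γ-enone 4 and 2-methylbut-3-en-2-ol 5.
- Feature used: C2 of the pyranone ring is a quaternary ether carbon bearing O1, CH3, C3H2 and the chain CH2 (C1'). This is the pattern left by O-attack on a methallyl group whose CH2–Pd has no β-hydrogen. C2'–C4'(OH)Me2 is alkene 5 itself, and C4 is already a ketone.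
- 4 comes from aldehyde 1 and methallyl Grignard 2, then oxidation. The arene is bought; the pyranone ring, the only ring formed, is closed in step 3.

Key step: step 3

Assumption: (S,S)-Bn-BOXAX (2,2'-bis[(4S)-4-benzyl-4,5-dihydrooxazol-2-yl]-1,1'-binaphthyl, a known ligand used in catalytic amount) is written as the antipode expected to give (R) at C2; if a test run shows the opposite sense, the (R,R)-ligand is used and nothing else changes.

**Route**

Step 1
Reactants: 1 5-(benzyloxy)-2-hydroxybenzaldehyde; 2 methallylmagnesium chloride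
Product: 3 rac-4-(benzyloxy)-2-(1-hydroxy-3-methylbut-3-en-1-yl)phenol
Conditions: 2 (2.3 equiv), THF, −78 to 0 °C; aq. NH4Cl
Reagents that add atoms: methallylmagnesium chloride (2), CC(=C)C[Mg]Cl
Why: Grignard 1,2-addition to the aldehyde after the first equivalent of 2 has deprotonated the phenol; the carbinol centre forms as a racemate, which does not matter because step 2 oxidises it.

Step 2
Reactants: 3 rac-4-(benzyloxy)-2-(1-hydroxy-3-methylbut-3-en-1-yl)phenol
Product: 4 1-[5-(benzyloxy)-2-hydroxyphenyl]-3-methylbut-3-en-1-one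
Conditions: activated MnO2 (15 equiv), CH2Cl2, 0 °C to rt; filtered through Celite and used at once
Reagents that add atoms: none
Why: Chemoselective benzylic alcohol oxidation with MnO2 under neutral heterogeneous conditions should leave the phenol, the benzyl ether and the non-conjugated 1,1-disubstituted alkene untouched.

Step 3
Reactants: 4 1-[5-(benzyloxy)-2-hydroxyphenyl]-3-methylbut-3-en-1-one; 5 2-methylbut-3-en-2-ol
Product: 7 (R)-6-(benzyloxy)-2-[(E)-4-hydroxy-4-methylpent-2-en-1-yl]-2-methylchroman-4-one, via (S)-alkylpalladium(II) trifluoroacetate 6 (not isolated)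
Conditions: Pd(OCOCF3)2 (10 mol%), (S,S)-Bn-BOXAX (40 mol%), p-benzoquinone (4 equiv), 5 (10 equiv), CH2Cl2, rt
Reagents that add atoms: 2-methylbut-3-en-2-ol (5), CC(C)(O)C=C
Why: Proposed new method: the phenoxide-bound Pd(II)–bis(oxazoline) complex should add across the 1,1-disubstituted alkene of 4 by oxypalladation, O1 going to the disubstituted carbon (future C2); the neopentyl-type alkylpalladium 6 has no β-hydrogen, so it inserts the monosubstituted alkene of 5 at its CH2 terminus and then β-hydride-eliminates to the E-allylic alcohol, while p-benzoquinone returns Pd(0) to Pd(II). The closest known reaction type is the enantioselective domino Wacker/Heck reaction of 2-(3-methylbut-3-enyl)phenols with acrylates under Pd(II)/BOXAX catalysis, which gives 2-methyl-2-alkylchromans; new here are the keto tether (which puts the chromanone oxidation level in place) and the unactivated tertiary allylic alcohol as terminating alkene. The pyranone ring closes in the 6-exo-trig mode (Markovnikov O-attack; the 7-endo mode would need attack at the CH2 terminus). C2 is the only new stereocentre and is set by the chiral ligand, which must deliver O1 to the Re face of the disubstituted alkene carbon to give (R). The step needs cyclisation to outrun conjugation of the β,γ-enone (hence base-free conditions and freshly made 4), and capture of 6 by 5 to outrun reversal of the oxypalladation, which the large excess of 5 and its Pd-coordinating hydroxyl should secure.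

Step 4
Reactants: 7 (R)-6-(benzyloxy)-2-[(E)-4-hydroxy-4-methylpent-2-en-1-yl]-2-methylchroman-4-one
Product: 9 (R)-6-hydroxy-2-(4-hydroxy-4-methylpentyl)-2-methylchroman-4-one, via saturated benzyl ether 8 (not isolated)
Conditions: H2 (1 atm), 10% Pd/C, EtOAc, rt
Reagents that add atoms: none
Why: Heterogeneous catalytic hydrogenation should saturate the disubstituted alkene and then hydrogenolyse the O-benzyl ether in one operation, while the electron-rich aryl ketone and the C2 centre stay untouched under neutral conditions.

Step 5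
Reactants: 9 (R)-6-hydroxy-2-(4-hydroxy-4-methylpentyl)-2-methylchroman-4-one
Product: 10 (R)-7-bromo-6-hydroxy-2-(4-hydroxy-4-methylpentyl)-2-methylchroman-4-one
Conditions: NBS (1.0 equiv), MeCN, −20 to 0 °C
Reagents that add atoms: N-bromosuccinimide, O=C1CCC(=O)N1Br
Why: Electrophilic aromatic bromination ortho to the free 6-OH (the para position is ring carbon C8a); of the two ortho sites C7 is open, whereas C5 is crowded by the adjacent C4 carbonyl, in line with the 4-bromination of 2,5-dialkoxybenzaldehydes.

**Compound list**

1 | 5-(benzyloxy)-2-hydroxybenzaldehyde | O=Cc1cc(OCc2ccccc2)ccc1O | starting material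
2 | methallylmagnesium chloride (2-methylallylmagnesium chloride) | CC(=C)C[Mg]Cl | starting material
3 | rac-4-(benzyloxy)-2-(1-hydroxy-3-methylbut-3-en-1-yl)phenol | CC(=C)CC(O)c1cc(OCc2ccccc2)ccc1O | intermediate
4 | 1-[5-(benzyloxy)-2-hydroxyphenyl]-3-methylbut-3-en-1-one | CC(=C)CC(=O)c1cc(OCc2ccccc2)ccc1O | intermediate
5 | 2-methylbut-3-en-2-ol | CC(C)(O)C=C | starting material
6 | {[(2S)-6-(benzyloxy)-2-methyl-4-oxochroman-2-yl]methyl}palladium(II) trifluoroacetate (bis(oxazoline) ligand on Pd omitted) | O=C(O[Pd]C[C@]1(C)CC(=O)c2cc(OCc3ccccc3)ccc2O1)C(F)(F)F | intermediate (not isolated)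
7 | (R)-6-(benzyloxy)-2-[(E)-4-hydroxy-4-methylpent-2-en-1-yl]-2-methylchroman-4-one | CC(C)(O)/C=C/C[C@]1(C)CC(=O)c2cc(OCc3ccccc3)ccc2O1 | intermediate
8 | (R)-6-(benzyloxy)-2-(4-hydroxy-4-methylpentyl)-2-methylchroman-4-one | CC(C)(O)CCC[C@]1(C)CC(=O)c2cc(OCc3ccccc3)ccc2O1 | intermediate (not isolated)
9 | (R)-6-hydroxy-2-(4-hydroxy-4-methylpentyl)-2-methylchroman-4-one | CC(C)(O)CCC[C@]1(C)CC(=O)c2cc(O)ccc2O1 | intermediate
10 | (R)-7-bromo-6-hydroxy-2-(4-hydroxy-4-methylpentyl)-2-methylchroman-4-one | CC(C)(O)CCC[C@]1(C)CC(=O)c2cc(O)c(Br)cc2O1 | target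

**Step count and risks**

Total step count: 5. Longest linear sequence: 5 steps (1 → 3 → 4 → 7 → 9 → 10).

Steps most likely to fail:

1. Step 3 (Proposed new method). The β,γ-enone may slip into conjugation, on standing after step 2 or under the Pd conditions, and then close by plain oxa-Michael addition to an achiral 2,2-dimethylchromanone. The alkylpalladium intermediate may also be captured too slowly by the unactivated alkene, or the keto tether may lower the face selectivity. Fallback with known chemistry: set out from carbinol 3, which has an sp3 tether and no acidic C–H between carbonyl and alkene. The domino oxypalladation/Heck reaction is run with methyl acrylate, the acceptor class for which it is established (Pd(OCOCF3)2, the same ligand, p-benzoquinone, CH2Cl2). This should give methyl (E)-4-[(2R)-6-(benzyloxy)-4-hydroxy-2-methylchroman-2-yl]but-2-enoate F1 as a pair of C4 epimers. MeMgBr (excess, THF, 0 °C) then adds twice to the ester to give (2R)-6-(benzyloxy)-2-[(E)-4-hydroxy-4-methylpent-2-en-1-yl]-2-methylchroman-4-ol F2. MnO2 oxidises the benzylic carbinol, erasing C4, and the route is rejoined at 7.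

2. Step 5. Site selectivity may be poor (attack at C5 instead of C7), or a second bromine may enter. Fallback: set out from 9 and replace the electrophilic substitution by a sterically governed C–H borylation. HBpin converts the phenol into (R)-2-(4-hydroxy-4-methylpentyl)-2-methyl-6-[(4,4,5,5-tetramethyl-1,3,2-dioxaborolan-2-yl)oxy]chroman-4-one F3. This O-boryl group steers Ir-catalysed borylation (B2pin2, [Ir(OMe)(cod)]2, 4,4'-di-tert-butylbipyridine, cyclohexane, 80 °C) to the ortho C–H that is not flanked by a second substituent. That gives (R)-2-(4-hydroxy-4-methylpentyl)-2-methyl-7-(4,4,5,5-tetramethyl-1,3,2-dioxaborolan-2-yl)-6-[(4,4,5,5-tetramethyl-1,3,2-dioxaborolan-2-yl)oxy]chroman-4-one F4. Methanolysis frees the phenol to give (R)-6-hydroxy-2-(4-hydroxy-4-methylpentyl)-2-methyl-7-(4,4,5,5-tetramethyl-1,3,2-dioxaborolan-2-yl)chroman-4-one F5. CuBr2 in MeOH/H2O then exchanges boron for bromine and the route is rejoined at 10.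

3. Step 4. The allylic tertiary C–O bond may be hydrogenolysed before the alkene is saturated, or the aryl ketone may be over-reduced during the longer exposure needed for debenzylation. Fallback: set out from 7 and separate the two events. The alkene is reduced without a metal by diimide (2-nitrobenzenesulfonylhydrazide, Et3N, CH2Cl2, rt), and 8 is isolated. A short hydrogenolysis of the benzyl ether (H2, Pd(OH)2/C, EtOAc), now without an allylic system, rejoins the route at 9.

**Further compounds**

F1 | step 3 | methyl (E)-4-[(2R)-6-(benzyloxy)-4-hydroxy-2-methylchroman-2-yl]but-2-enoate (C4 epimers) | COC(=O)/C=C/C[C@]1(C)CC(O)c2cc(OCc3ccccc3)ccc2O1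
F2 | step 3 | (2R)-6-(benzyloxy)-2-[(E)-4-hydroxy-4-methylpent-2-en-1-yl]-2-methylchroman-4-ol (C4 epimers) | CC(C)(O)/C=C/C[C@]1(C)CC(O)c2cc(OCc3ccccc3)ccc2O1
F3 | step 5 | (R)-2-(4-hydroxy-4-methylpentyl)-2-methyl-6-[(4,4,5,5-tetramethyl-1,3,2-dioxaborolan-2-yl)oxy]chroman-4-one | CC(C)(O)CCC[C@]1(C)CC(=O)c2cc(OB3OC(C)(C)C(C)(C)O3)ccc2O1
F4 | step 5 | (R)-2-(4-hydroxy-4-methylpentyl)-2-methyl-7-(4,4,5,5-tetramethyl-1,3,2-dioxaborolan-2-yl)-6-[(4,4,5,5-tetramethyl-1,3,2-dioxaborolan-2-yl)oxy]chroman-4-one | CC(C)(O)CCC[C@]1(C)CC(=O)c2cc(OB3OC(C)(C)C(C)(C)O3)c(B4OC(C)(C)C(C)(C)O4)cc2O1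
F5 | step 5 | (R)-6-hydroxy-2-(4-hydroxy-4-methylpentyl)-2-methyl-7-(4,4,5,5-tetramethyl-1,3,2-dioxaborolan-2-yl)chroman-4-one | CC(C)(O)CCC[C@]1(C)CC(=O)c2cc(O)c(B3OC(C)(C)C(C)(C)O3)cc2O1
F0 | step 4 | none | none
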